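**Retrosynthetic overview**
- Target 16 is cut between ring carbon C1 (the quaternary, methyl-bearing carbon of the cyclohexene, ring C) and the alkene CH. Both carbons are first placed on one boron atom (tert-alkylboron from 11, E-alkenylboron from alkyne 5) and then joined by an iodine-triggered 1,2-shift of Zweifel type, which also gives the Z alkene.
- Feature that makes this possible: C1 is a fully substituted sp3 carbon of ring C bonded directly to an sp2 CH of a 1,2-disubstituted Z alkene, and the coumarin on the neighbouring ring carbon C2 is cis to that alkene. A C1–B bond cis to the aryl maps onto the target through a stereoretentive shift, and an E-alkenylborane maps onto the Z alkene.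
- Trifluoroborate 11 comes from boronate 10, made by syn 1,2-arylboration of the C2-symmetric 1,4-dimethylcyclohexa-1,3-diene 8 with 8-iodocoumarin 2 and B2pin2 9. This sets both stereocentres and leaves the C3=C4(CH3) alkene where the target needs it.
- 2 and 5 come from 5,7-dimethoxycoumarin 1 (iodination; Sonogashira coupling and desilylation); 8 comes from 4-methylcyclohex-2-enone 6 (dienyl triflate, methylation).
- No ring is formed in the route: ring C and both coumarin bicycles are bought intact.

Key step: step 8

Assumption: electrophilic iodination of 1 occurs mainly at C8 (flanked by the 7-OCH3 and the ring oxygen, para to the 5-OCH3); minor C6 and C3 iodides would be removed by chromatography.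
Assumption: the antipode of the chiral NHC ligand in step 6 that leads to the (1R,2R) series would be identified by assay; the route is written for that antipode.

Step 1
Reactants: 1 5,7-dimethoxy-2H-chromen-2-one (citropten)
Product: 2 8-iodo-5,7-dimethoxy-2H-chromen-2-one
Conditions: NIS (1.05 equiv), TFA (0.3 equiv), MeCN, 0 °C to rt
Reagents that add atoms: N-iodosuccinimide, O=C1CCC(=O)N1I
Why: Electrophilic aromatic iodination should go to C8, the most activated and less hindered free position of the dimethoxylated ring.

Step 2
Reactants: 2 8-iodo-5,7-dimethoxy-2H-chromen-2-one; 3 ethynyltrimethylsilane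
Product: 4 5,7-dimethoxy-8-[(trimethylsilyl)ethynyl]-2H-chromen-2-one
Conditions: PdCl2(PPh3)2 (3 mol %), CuI (5 mol %), Et3N, THF, 50 °C
Reagents that add atoms: none
Why: Sonogashira coupling of an aryl iodide with a terminal alkyne is reliable and leaves the lactone untouched.

Step 3
Reactants: 4 5,7-dimethoxy-8-[(trimethylsilyl)ethynyl]-2H-chromen-2-one
Product: 5 8-ethynyl-5,7-dimethoxy-2H-chromen-2-one
Conditions: K2CO3 (0.1 equiv), MeOH–THF, 0 °C, short reaction time; AcOH quench
Reagents that add atoms: none
Why: Carbonate-catalysed methanolysis of the C(sp)–Si bond (protodesilylation) is fast enough at 0 °C that the lactone should stay closed.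

Step 4
Reactants: 6 4-methylcyclohex-2-en-1-one (racemic)
Product: 7 4-methylcyclohexa-1,3-dien-1-yl trifluoromethanesulfonate
Conditions: Tf2O (1.1 equiv), 2,6-di-tert-butyl-4-methylpyridine (1.2 equiv), CH2Cl2, 0 °C to rt
Reagents that add atoms: trifluoromethanesulfonic anhydride, O=S(=O)(OS(=O)(=O)C(F)(F)F)C(F)(F)F
Why: O-sulfonylation of the enone followed by loss of the γ proton under equilibrating conditions should give the through-conjugated dienyl triflate (dienol triflate formation), which also removes the stereocentre of 6.

Step 5
Reactants: 7 4-methylcyclohexa-1,3-dien-1-yl trifluoromethanesulfonate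
Product: 8 1,4-dimethylcyclohexa-1,3-diene
Conditions: MeMgBr (1.3 equiv), Fe(acac)3 (5 mol %), THF–NMP, −30 to 0 °C; careful distillation (volatile product)
Reagents that add atoms: methylmagnesium bromide, C[Mg]Br
Why: Iron-catalysed Kumada-type cross-coupling of alkenyl triflates with methyl Grignard reagent is a known way to place a methyl group without isomerising the diene.

Step 6
Reactants: 8 1,4-dimethylcyclohexa-1,3-diene (2 equiv); 2 8-iodo-5,7-dimethoxy-2H-chromen-2-one; 9 bis(pinacolato)diboron
Product: 10 2-[(1R,2R)-2-(5,7-dimethoxy-2-oxo-2H-chromen-8-yl)-1,4-dimethylcyclohex-3-en-1-yl]-4,4,5,5-tetramethyl-1,3,2-dioxaborolane (boron and aryl cis)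
Conditions: [trans-1,3-bis(2-isopropylphenyl)-4,5-diphenylimidazolidin-2-ylidene]CuCl (10 mol %, the enantiomer that gives 10), Pd(OAc)2 (3 mol %), RuPhos (6 mol %), NaOtBu (1.5 equiv), toluene–THF, 0 °C to rt; NH4Cl (aq.) work-up
Reagents that add atoms: none
Why: Proposed new method: a chiral NHC–Cu–Bpin species should add syn across one C=C of the C2-symmetric diene with boron at the methyl-bearing terminus (the only regiochemistry that gives an allylcopper), and stereoretentive Cu-to-Pd transmetalation to the arylpalladium iodide followed by C–C reductive elimination at the secondary allyl terminus should place the aryl cis to boron and leave the other alkene untouched, the ligand on copper choosing between the two enantiomeric modes of addition and so setting both stereocentres; the closest known reaction type is the Cu/Pd-cooperative 1,2-arylboration of isoprene and of cyclic 1,3-dienes (borylcupration at a fully substituted carbon being known from conjugate borylation of β,β-disubstituted enones), which has not been shown for a diene terminus that becomes a tertiary boronate.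

Step 7
Reactants: 10 pinacol boronate (1R,2R)
Product: 11 potassium [(1R,2R)-2-(5,7-dimethoxy-2-oxo-2H-chromen-8-yl)-1,4-dimethylcyclohex-3-en-1-yl]trifluoroborate
Conditions: KHF2 (4.5 M aq., 4 equiv), MeOH, rt; azeotropic removal of pinacol
Reagents that add atoms: potassium hydrogen difluoride, [K+].F[H-]F
Why: Exchange of the pinacol ester for fluoride at boron (trifluoroborate formation) does not touch the C–B bond, so the configuration at C1 is kept.

Step 8
Reactants: 11 potassium trifluoroborate (1R,2R); 5 8-ethynyl-5,7-dimethoxy-2H-chromen-2-one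
Product: 16 target CNP0164660.3, via dichloroborane 12 (not isolated), via chlorohydridoborane 13 (not isolated), via E-alkenylchloroborane 14 (not isolated), via sodium dimethoxyborate 15 (not isolated)
Conditions: SiCl4 (1.1 equiv), MeCN–CH2Cl2, 0 °C; Et3SiH (1.05 equiv), 5 (1.05 equiv), 0 °C to rt; NaOMe (excess), MeOH–THF, −78 °C; I2 (1.2 equiv), THF, −78 to 0 °C; Na2S2O3 (aq.), then 1 M HCl work-up
Reagents that add atoms: none
Why: Fluoride abstraction by SiCl4 should turn 11 into dichloroborane 12, Si–H/B–Cl exchange with Et3SiH should give the tert-alkyl(chloro)hydridoborane 13, and this bulky B–H should add syn and anti-Markovnikov to the terminal alkyne of 5, so that both carbons of the bond to be made sit on one boron in 14, which serves as a traceless tether. Methoxide then forms borate 15, iodine activates the boron-bound E alkene as an iodonium ion, the tertiary ring carbon C1 (the only carbon group on boron besides the alkenyl) shifts from boron to the adjacent alkene carbon, and methoxide-induced anti elimination of the boron group and iodide gives the alkene with inverted geometry, that is Z. The closest known reaction types are the Zweifel olefination in its alkyl(alkenyl)haloborane form (hydroboration of a 1-alkyne by an alkylhaloborane, then NaOMe and I2) and the Zweifel olefination of tertiary boronic esters. No ring is closed. No new stereocentre is formed: C1 keeps the configuration set in step 6 because the 1,2-shift is stereoretentive, and the Z geometry follows from syn hydroboration plus anti migration and anti elimination. The step needs monohydroboration of the alkyne in the presence of the ring alkene and the two lactone C=C bonds, which the bulk of the tert-alkylborane and the higher reactivity of the 1-alkyne should secure, and it needs the lactones and electron-rich arenes to survive methoxide and iodine, which low temperature, limited base and an acidic work-up that recloses any opened lactone should secure.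

**Compound list**
1 | 5,7-dimethoxy-2H-chromen-2-one (citropten) | COc1cc(OC)c2ccc(=O)oc2c1 | starting material
2 | 8-iodo-5,7-dimethoxy-2H-chromen-2-one | COc1cc(OC)c2ccc(=O)oc2c1I | intermediate
3 | ethynyltrimethylsilane | C#C[Si](C)(C)C | starting material
4 | 5,7-dimethoxy-8-[(trimethylsilyl)ethynyl]-2H-chromen-2-one | COc1cc(OC)c2ccc(=O)oc2c1C#C[Si](C)(C)C | intermediate
5 | 8-ethynyl-5,7-dimethoxy-2H-chromen-2-one | COc1cc(OC)c2ccc(=O)oc2c1C#C | intermediate
6 | 4-methylcyclohex-2-en-1-one (racemic) | CC1CCC(=O)C=C1 | starting material
7 | 4-methylcyclohexa-1,3-dien-1-yl trifluoromethanesulfonate | CC1=CC=C(OS(=O)(=O)C(F)(F)F)CC1 | intermediate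
8 | 1,4-dimethylcyclohexa-1,3-diene | CC1=CC=C(C)CC1 | intermediate
9 | bis(pinacolato)diboron | CC1(C)OB(OC1(C)C)B1OC(C)(C)C(C)(C)O1 | starting material
10 | 2-[(1R,2R)-2-(5,7-dimethoxy-2-oxo-2H-chromen-8-yl)-1,4-dimethylcyclohex-3-en-1-yl]-4,4,5,5-tetramethyl-1,3,2-dioxaborolane | CC1(C)OB(OC1(C)C)[C@@]1(C)CCC(C)=C[C@H]1c1c(OC)cc(OC)c2ccc(=O)oc12 | intermediate
11 | potassium [(1R,2R)-2-(5,7-dimethoxy-2-oxo-2H-chromen-8-yl)-1,4-dimethylcyclohex-3-en-1-yl]trifluoroborate | [K+].F[B-](F)(F)[C@@]1(C)CCC(C)=C[C@H]1c1c(OC)cc(OC)c2ccc(=O)oc12 | intermediate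
12 | dichloro[(1R,2R)-2-(5,7-dimethoxy-2-oxo-2H-chromen-8-yl)-1,4-dimethylcyclohex-3-en-1-yl]borane | ClB(Cl)[C@@]1(C)CCC(C)=C[C@H]1c1c(OC)cc(OC)c2ccc(=O)oc12 | intermediate
13 | chloro[(1R,2R)-2-(5,7-dimethoxy-2-oxo-2H-chromen-8-yl)-1,4-dimethylcyclohex-3-en-1-yl]borane (B–H) | Cl[BH][C@@]1(C)CCC(C)=C[C@H]1c1c(OC)cc(OC)c2ccc(=O)oc12 | intermediate
14 | chloro[(E)-2-(5,7-dimethoxy-2-oxo-2H-chromen-8-yl)ethenyl][(1R,2R)-2-(5,7-dimethoxy-2-oxo-2H-chromen-8-yl)-1,4-dimethylcyclohex-3-en-1-yl]borane | COc1cc(OC)c2ccc(=O)oc2c1/C=C/B(Cl)[C@@]1(C)CCC(C)=C[C@H]1c1c(OC)cc(OC)c2ccc(=O)oc12 | intermediate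
15 | sodium [(E)-2-(5,7-dimethoxy-2-oxo-2H-chromen-8-yl)ethenyl][(1R,2R)-2-(5,7-dimethoxy-2-oxo-2H-chromen-8-yl)-1,4-dimethylcyclohex-3-en-1-yl]dimethoxyborate | [Na+].COc1cc(OC)c2ccc(=O)oc2c1/C=C/[B-](OC)(OC)[C@@]1(C)CCC(C)=C[C@H]1c1c(OC)cc(OC)c2ccc(=O)oc12 | intermediate
16 | 8-[(Z)-2-[(1R,2R)-2-(5,7-dimethoxy-2-oxo-2H-chromen-8-yl)-1,4-dimethylcyclohex-3-en-1-yl]ethenyl]-5,7-dimethoxy-2H-chromen-2-one (CNP0164660.3) | COc1cc(OC)c2ccc(=O)oc2c1/C=C\[C@@]1(C)CCC(C)=C[C@H]1c1c(OC)cc(OC)c2ccc(=O)oc12 | target

**Step count and risks**
Total step count: 8. Longest linear sequence: 5 steps (6 → 7 → 8 → 10 → 11 → 16).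

Steps most likely to fail:

1. Step 6 (Proposed new method). Borylcupration at a fully substituted diene terminus may be too slow, so that the copper boryl is consumed by conjugate borylation of the lactone, the allyl group is captured at the wrong terminus, or the syn course is eroded by a stereoinvertive transmetalation. Fallback with known chemistry, setting out from 2 and coming back at 10: Heck reaction of 2 with isoprene (Pd(OAc)2, P(o-tol)3, Et3N, DMF, sealed tube) should give 8-[(E)-3-methylbuta-1,3-dien-1-yl]-5,7-dimethoxy-2H-chromen-2-one F1. Thermal Diels–Alder reaction of F1 with isopropenylboronic acid pinacol ester (toluene, 120–130 °C, BHT) should give the tertiary boronate with ortho/para regiochemistry. The cis diastereomer, racemic cis boronate F2, would be separated by chromatography and resolved on a chiral stationary phase to give 10. This fallback gives up catalyst control of both diastereo- and enantioselectivity.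

2. Step 8 (key step). The chlorohydridoborane may form incompletely or lose its tertiary alkyl group by retro-hydroboration; the tertiary group may migrate poorly so that iodine cleaves the alkenyl–boron bond instead; or methoxide may open a lactone and the resulting phenoxide ring may be iodinated. Fallback setting out from 10 and coming back at 16: Matteson homologation of 10 with LiCH2Cl made in situ (ICH2Cl, nBuLi, THF, −78 °C to rt) should give the homologated pinacol boronate F3 (CH2B on the face of the aryl, configuration at C1 retained). Oxidation (NaBO3·4H2O, THF–H2O) should give the neopentyl alcohol F4, and Dess–Martin oxidation the non-enolisable aldehyde F5. Ohira–Bestmann homologation (dimethyl (1-diazo-2-oxopropyl)phosphonate, K2CO3, MeOH) should give the terminal alkyne F6. Sonogashira coupling with 2 should give the diarylalkyne F7, and semihydrogenation (Pd/CaCO3 poisoned with Pb(OAc)2, quinoline, H2) should give 16. In this fallback the C1–CH bond is made by the homologation and the convergence is moved to the aryl–alkyne bond.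

3. Step 4. Deprotonation of the O-sulfonylated enone at the α′ position instead of the γ position would give the cross-conjugated triflate, and the volatile products of steps 4 and 5 may be lost on isolation. Fallback setting out from 6 and coming back at 8: 1,2-addition of MeMgBr in the presence of CeCl3 (THF, −78 °C) should give 1,4-dimethylcyclohex-2-en-1-ol F8. Dehydration under equilibrating conditions (catalytic p-TsOH, pentane, rt) should give the most substituted conjugated diene 8, which would be used as a solution.

Further compounds
F1 | step 6 | 8-[(E)-3-methylbuta-1,3-dien-1-yl]-5,7-dimethoxy-2H-chromen-2-one | COc1cc(OC)c2ccc(=O)oc2c1/C=C/C(C)=C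
F2 | step 6 | racemic cis boronate (racemate of 10, boron and aryl cis) | CC1(C)OB(OC1(C)C)[C@@]1(C)CCC(C)=C[C@H]1c1c(OC)cc(OC)c2ccc(=O)oc12.CC1(C)OB(OC1(C)C)[C@]1(C)CCC(C)=C[C@@H]1c1c(OC)cc(OC)c2ccc(=O)oc12
F3 | step 8 | homologated pinacol boronate, 2-{[cis-2-(5,7-dimethoxy-2-oxo-2H-chromen-8-yl)-1,4-dimethylcyclohex-3-en-1-yl]methyl}-4,4,5,5-tetramethyl-1,3,2-dioxaborolane (CH2B cis to aryl) | CC1(C)OB(OC1(C)C)C[C@@]1(C)CCC(C)=C[C@H]1c1c(OC)cc(OC)c2ccc(=O)oc12
F4 | step 8 | neopentyl alcohol, 8-[cis-6-(hydroxymethyl)-3,6-dimethylcyclohex-2-en-1-yl]-5,7-dimethoxy-2H-chromen-2-one (CH2OH cis to aryl) | OC[C@@]1(C)CCC(C)=C[C@H]1c1c(OC)cc(OC)c2ccc(=O)oc12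
F5 | step 8 | aldehyde, cis-2-(5,7-dimethoxy-2-oxo-2H-chromen-8-yl)-1,4-dimethylcyclohex-3-ene-1-carbaldehyde (CHO cis to aryl) | O=C[C@@]1(C)CCC(C)=C[C@H]1c1c(OC)cc(OC)c2ccc(=O)oc12
F6 | step 8 | terminal alkyne, 8-[cis-6-ethynyl-3,6-dimethylcyclohex-2-en-1-yl]-5,7-dimethoxy-2H-chromen-2-one (ethynyl cis to aryl) | C#C[C@@]1(C)CCC(C)=C[C@H]1c1c(OC)cc(OC)c2ccc(=O)oc12
F7 | step 8 | diarylalkyne, the alkyne analogue of 16 (C≡C in place of the Z alkene, same ring configuration) | COc1cc(OC)c2ccc(=O)oc2c1C#C[C@@]1(C)CCC(C)=C[C@H]1c1c(OC)cc(OC)c2ccc(=O)oc12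
F8 | step 4 | 1,4-dimethylcyclohex-2-en-1-ol (mixture of stereoisomers) | CC1CCC(C)(O)C=C1
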